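**Retrosynthetic overview**

- Locants: ring C (syringyl)–C7–C8–C9, ring B–C7'–C8'–C9', ring A–C7''–C8''–C9''; ethers C7–O–C9', C7'–O–C9, C8''–O–C4'.
- End game: global desilylation; the C7'–O–C9 tetrahydrofuran is closed through the ring B benzylic cation of a diol made from a furofuranone-derived lactol and an aryllithium that already carries ring A and the threo C7''/C8'' chain (Evans syn aldol).
- Key disconnection, a (3+2) annulation of a donor-acceptor cyclopropane lactone with formaldehyde: benzylic C7 (donor: para-oxygenated ring C) and C8' (alpha to the C7' lactone carbonyl) are 1,3-related through C8 and bridged in the target by O–C9'. A C7–C8' cyclopropane bond is therefore push-pull, and cutting O–C7 and C8'–C9' leaves formaldehyde and a 6-aryl-3-oxabicyclo[3.1.0]hexan-2-one.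
- The cyclopropane is made with ring C endo, from a Z-allylic diazoacetate by catalytic asymmetric intramolecular cyclopropanation (sets C8 and C8'). Invertive capture at C7, the course of the known diester annulation, then gives exo ring C, and full ionisation at C7 would lead to the same epimer.
- Ring order: cyclopropane and lactone (step 6), tetrahydrofuran O–C7–C8–C8'–C9' (step 7), tetrahydrofuran O–C7'–C8'–C8–C9 (step 16).

Key step: step 7

Assumption: Rh2(5S-MEPY)4 (dirhodium tetrakis[methyl (5S)-2-oxopyrrolidine-5-carboxylate]) is taken to induce the (1R,5S) sense at the ring-fusion carbons, as recalled for allyl and Z-allylic diazoacetates; should the lactone prove antipodal, Rh2(5R-MEPY)4 is used instead.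

**Route**

Step 1
Reactants: 1 syringaldehyde (4-hydroxy-3,5-dimethoxybenzaldehyde)
Product: 2 3,5-dimethoxy-4-(triisopropylsilyloxy)benzaldehyde
Conditions: TIPSCl, imidazole, DMAP (cat.), DMF, 40 °C
Reagents that add atoms: chlorotriisopropylsilane (TIPSCl), CC(C)[Si](Cl)(C(C)C)C(C)C
Why: Imidazole-promoted silyl ether formation masks the hindered phenol, which would otherwise quench the phosphonate anion, the hydride and the Lewis acid of later steps; the aldehyde is not touched.

Step 2
Reactants: 2 3,5-dimethoxy-4-(triisopropylsilyloxy)benzaldehyde; 3 methyl bis(2,2,2-trifluoroethyl)phosphonoacetate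
Product: 4 methyl (Z)-3-[3,5-dimethoxy-4-(triisopropylsilyloxy)phenyl]prop-2-enoate
Conditions: 3, KN(SiMe3)2, 18-crown-6, THF, −78 °C; then 2
Reagents that add atoms: none
Why: Still–Gennari variant of the Horner–Wadsworth–Emmons olefination: the trifluoroethyl phosphonate eliminates fast from the kinetic adduct under non-coordinating conditions and should give the Z-enoate, the geometry that later places ring C endo on the cyclopropane.

Step 3
Reactants: 4 methyl (Z)-3-[3,5-dimethoxy-4-(triisopropylsilyloxy)phenyl]prop-2-enoate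
Product: 5 (Z)-3-[3,5-dimethoxy-4-(triisopropylsilyloxy)phenyl]prop-2-en-1-ol
Conditions: i-Bu2AlH (2.5 equiv), CH2Cl2, −78 °C; aq. potassium sodium tartrate
Reagents that add atoms: none
Why: 1,2-Reduction of the ester by i-Bu2AlH at low temperature gives the allylic alcohol without touching the Z double bond or the aryl silyl ether.

Step 4
Reactants: 5 (Z)-3-[3,5-dimethoxy-4-(triisopropylsilyloxy)phenyl]prop-2-en-1-ol; 6 bromoacetyl bromide
Product: 7 (Z)-3-[3,5-dimethoxy-4-(triisopropylsilyloxy)phenyl]prop-2-en-1-yl 2-bromoacetate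
Conditions: NaHCO3, MeCN, 0 °C
Reagents that add atoms: none
Why: O-Acylation of the primary allylic alcohol by the acid bromide (esterification), with solid bicarbonate taking up HBr so that the acid-labile electron-rich cinnamyl ester does not ionise.

Step 5
Reactants: 7 (Z)-3-[3,5-dimethoxy-4-(triisopropylsilyloxy)phenyl]prop-2-en-1-yl 2-bromoacetate
Product: 8 (Z)-3-[3,5-dimethoxy-4-(triisopropylsilyloxy)phenyl]prop-2-en-1-yl 2-diazoacetate
Conditions: TsNHNHTs, DBU, THF, 0 °C
Reagents that add atoms: N,N'-ditosylhydrazine, Cc1ccc(cc1)S(=O)(=O)NNS(=O)(=O)c1ccc(C)cc1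
Why: Fukuyama diazoacetate synthesis: N-alkylation of ditosylhydrazine by the bromoacetate followed by two base-induced eliminations of sulfinate gives the diazo ester under conditions that leave the Z-allylic ester and the silyl ether alone.

Step 6
Reactants: 8 (Z)-3-[3,5-dimethoxy-4-(triisopropylsilyloxy)phenyl]prop-2-en-1-yl 2-diazoacetate
Product: 9 (1R,5S,6R)-6-[3,5-dimethoxy-4-(triisopropylsilyloxy)phenyl]-3-oxabicyclo[3.1.0]hexan-2-one (ring C endo)
Conditions: Rh2(5S-MEPY)4 (1 mol %), CH2Cl2, reflux, slow addition of 8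
Reagents that add atoms: none
Why: Doyle-type enantioselective intramolecular cyclopropanation: the rhodium carbenoid adds stereospecifically to the Z alkene, so ring C and C9 end cis (ring C endo) and C7 follows from the alkene geometry, while the chiral carboxamidate ligands, which are at their best with Z-allylic diazoacetates, set C8' and C8 as (1R,5S).

Step 7
Reactants: 9 (1R,5S,6R)-6-[3,5-dimethoxy-4-(triisopropylsilyloxy)phenyl]-3-oxabicyclo[3.1.0]hexan-2-one; 10 formaldehyde (used as paraformaldehyde)
Product: 11 (3aS,4R,6aS)-4-[3,5-dimethoxy-4-(triisopropylsilyloxy)phenyl]tetrahydro-1H,3H-furo[3,4-c]furan-1-one (furofuranone; C7' is the carbonyl; ring C exo)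
Conditions: paraformaldehyde (5 equiv), Sc(OTf)3 (20 mol %), 4 Å MS, CH2Cl2, 0 °C → rt
Reagents that add atoms: none
Why: Proposed new method: Sc(OTf)3 on the lactone carbonyl and donation from the para-oxygenated ring C should polarise the push-pull C7–C8' bond of 9 (the only cyclopropane bond that is both benzylic and alpha to the carbonyl, and the external bond that overlaps with the carbonyl pi system); the oxygen of formaldehyde should then attack C7 from the side opposite C8' (O–C7 bond) to give a scandium lactone enolate tethered to an O=CH2+ unit, and the enolate carbon should close on that unit (C8'–C9' bond). The closest known reaction type is the Lewis acid catalysed (3+2) annulation of 2-arylcyclopropane-1,1-diesters with aldehydes, which follows this course; here only one acceptor is present and the aldehyde is formaldehyde, so the strain of the fused bicycle and the strong donor must supply the missing activation. The tetrahydrofuran ring is closed in the C–C bond-forming event, a 5-(enolexo)-endo-trig aldol-type attack on the oxocarbenium ion. C8' is re-formed with retention because C9' is delivered through a tether that hangs from C7 on the face where the cyclopropane stood, so only the cis-fused bicycle can arise and the untouched C8 centre controls it; C7 is set by the invertive attack, which turns endo ring C of 9 into exo ring C of 11. The step needs C–O before C–C bond formation (an intermolecular aldol of the free enolate would put C9' trans to C7 and could not cyclise) and exo ring C; the first is favoured because a benzylic cation or ion pair is captured by a carbonyl oxygen faster than a scandium-bound enolate adds to formaldehyde, and the second is expected under either mechanism, since after full ionisation at C7 closure should place ring C on the convex face.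

Step 8
Reactants: 11 (3aS,4R,6aS)-4-[3,5-dimethoxy-4-(triisopropylsilyloxy)phenyl]tetrahydro-1H,3H-furo[3,4-c]furan-1-one
Product: 12 (3aS,4R,6aS)-4-[3,5-dimethoxy-4-(triisopropylsilyloxy)phenyl]tetrahydro-1H,3H-furo[3,4-c]furan-1-ol (lactol; both anomers)
Conditions: i-Bu2AlH (1.1 equiv), CH2Cl2, −78 °C; aq. potassium sodium tartrate
Reagents that add atoms: none
Why: Half-reduction of the gamma-lactone by i-Bu2AlH stops at the aluminium hemiacetal at −78 °C and gives the lactol on work-up; no ring stereocentre is touched.

Step 9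
Reactants: 13 4-bromo-2-methoxyphenol; 14 bromoacetic acid
Product: 15 2-(4-bromo-2-methoxyphenoxy)acetic acid
Conditions: NaOH, H2O, reflux; then HCl
Reagents that add atoms: none
Why: Williamson ether synthesis: the phenoxide displaces bromide from bromoacetate (SN2) and acidification gives the aryloxyacetic acid.

Step 10
Reactants: 15 2-(4-bromo-2-methoxyphenoxy)acetic acid; 16 (R)-4-benzyloxazolidin-2-one
Product: 18 (R)-4-benzyl-3-[2-(4-bromo-2-methoxyphenoxy)acetyl]oxazolidin-2-one, via mixed pivalic anhydride 17 (not isolated)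
Conditions: PivCl, Et3N, THF, −20 °C; then 16, LiCl, −20 °C → rt
Reagents that add atoms: none
Why: N-Acylation of the Evans oxazolidinone through the mixed pivalic anhydride (Et3N/LiCl procedure), the auxiliary attacking the less hindered aryloxyacetyl carbonyl.

Step 11
Reactants: 19 vanillin (4-hydroxy-3-methoxybenzaldehyde)
Product: 20 3-methoxy-4-(triisopropylsilyloxy)benzaldehyde
Conditions: TIPSCl, imidazole, DMF, rt
Reagents that add atoms: chlorotriisopropylsilane (TIPSCl), CC(C)[Si](Cl)(C(C)C)C(C)C
Why: Silyl ether formation protects the ring A phenol against the boron enolate, the hydride and the organolithium steps.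

Step 12
Reactants: 18 (R)-4-benzyl-3-[2-(4-bromo-2-methoxyphenoxy)acetyl]oxazolidin-2-one; 20 3-methoxy-4-(triisopropylsilyloxy)benzaldehyde
Product: 22 (R)-4-benzyl-3-[(2R,3S)-2-(4-bromo-2-methoxyphenoxy)-3-hydroxy-3-[3-methoxy-4-(triisopropylsilyloxy)phenyl]propanoyl]oxazolidin-2-one, via Z-dibutylboron enolate 21 (not isolated)
Conditions: n-Bu2BOTf, i-Pr2NEt, CH2Cl2, −78 → 0 °C; 20, −78 → 0 °C; then H2O2, MeOH, pH 7 buffer
Reagents that add atoms: none
Why: Evans syn aldol reaction: the Z-dibutylboron enolate reacts with the aldehyde through a Zimmerman–Traxler chair on the enolate face not shielded by the benzyl group of the (R)-auxiliary, which sets C8'' and C7'' as the syn (2R,3S) adduct, that is the threo (7''S,8''S) pattern of the target.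

Step 13
Reactants: 22 the syn aldol adduct
Product: 23 (1S,2S)-2-(4-bromo-2-methoxyphenoxy)-1-[3-methoxy-4-(triisopropylsilyloxy)phenyl]propane-1,3-diol
Conditions: LiBH4, THF–H2O, 0 °C
Reagents that add atoms: none
Why: Reductive cleavage of the imide by LiBH4 (hydride attack at the exocyclic carbonyl) gives the primary alcohol C9'' and returns the auxiliary; neither stereocentre is epimerised under these conditions.

Step 14
Reactants: 23 (1S,2S)-2-(4-bromo-2-methoxyphenoxy)-1-[3-methoxy-4-(triisopropylsilyloxy)phenyl]propane-1,3-diol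
Product: 24 1,3-bis(tert-butyldimethylsilyl) ether of 23 (aryl bromide carrying ring A, ring B and the protected chain)
Conditions: TBSOTf (2.5 equiv), 2,6-lutidine, CH2Cl2, 0 °C
Reagents that add atoms: tert-butyldimethylsilyl trifluoromethanesulfonate (TBSOTf), CC(C)(C)[Si](C)(C)OS(=O)(=O)C(F)(F)F
Why: Silylation of the primary and the hindered benzylic hydroxyl with the silyl triflate gives an aryl bromide without acidic hydrogen for the halogen–metal exchange.

Step 15
Reactants: 12 lactol; 24 aryl bromide
Product: 26 diol with free C9–OH and C7'–OH (both C7' epimers) in which ring B is bonded to C7' and the first tetrahydrofuran is intact, via aryllithium 25 (not isolated)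
Conditions: 24, t-BuLi (2 equiv), THF, −78 °C; 12, n-BuLi (1 equiv), THF, −78 °C; mix, −78 → 0 °C; aq. NH4Cl
Reagents that add atoms: none
Why: Bromine–lithium exchange followed by 1,2-addition of the aryllithium to the aldehyde tautomer of the lactol, whose hydroxyl proton is removed beforehand by a sacrificial base so that the valuable aryllithium is not spent on it; the new carbinol centre C7' forms as a mixture, which does not matter because it is ionised in the next step.

Step 16
Reactants: 26 diol
Product: 27 tetrasilylated furofuran (target with both phenols as triisopropylsilyl ethers and C7''–OH and C9''–OH as tert-butyldimethylsilyl ethers)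
Conditions: BF3·OEt2 (0.3 equiv), 4 Å MS, CH2Cl2, −40 → 0 °C
Reagents that add atoms: none
Why: Lewis acid SN1 cycloetherification: the para-alkoxybenzylic alcohol ionises to a quinone-methide-like cation that the C9 hydroxyl captures 5-exo-trig, ring B taking the exo position on the convex face of the cis-fused bicycle, so both carbinol epimers should converge on (7'R).

Step 17
Reactants: 27 tetrasilylated furofuran
Product: 28 CNP0255927.3 (target)
Conditions: Bu4NF, AcOH, THF, 0 °C → rt
Reagents that add atoms: none
Why: Fluoride-mediated desilylation, buffered with acetic acid to keep the liberated phenoxides and the benzylic ethers from base-induced damage, removes the two aryl and the two alkyl silyl ethers.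

**Compound list**

1 | syringaldehyde | COc1cc(C=O)cc(OC)c1O | starting material
2 | 3,5-dimethoxy-4-(triisopropylsilyloxy)benzaldehyde | COc1cc(C=O)cc(OC)c1O[Si](C(C)C)(C(C)C)C(C)C | intermediate
3 | methyl bis(2,2,2-trifluoroethyl)phosphonoacetate | COC(=O)CP(=O)(OCC(F)(F)F)OCC(F)(F)F | starting material
4 | methyl (Z)-3-[3,5-dimethoxy-4-(triisopropylsilyloxy)phenyl]prop-2-enoate | COC(=O)/C=C\c1cc(OC)c(O[Si](C(C)C)(C(C)C)C(C)C)c(OC)c1 | intermediate
5 | (Z)-3-[3,5-dimethoxy-4-(triisopropylsilyloxy)phenyl]prop-2-en-1-ol | OC/C=C\c1cc(OC)c(O[Si](C(C)C)(C(C)C)C(C)C)c(OC)c1 | intermediate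
6 | bromoacetyl bromide | O=C(Br)CBr | starting material
7 | (Z)-3-[3,5-dimethoxy-4-(triisopropylsilyloxy)phenyl]prop-2-en-1-yl 2-bromoacetate | BrCC(=O)OC/C=C\c1cc(OC)c(O[Si](C(C)C)(C(C)C)C(C)C)c(OC)c1 | intermediate
8 | (Z)-3-[3,5-dimethoxy-4-(triisopropylsilyloxy)phenyl]prop-2-en-1-yl 2-diazoacetate | [N-]=[N+]=CC(=O)OC/C=C\c1cc(OC)c(O[Si](C(C)C)(C(C)C)C(C)C)c(OC)c1 | intermediate
9 | (1R,5S,6R)-6-[3,5-dimethoxy-4-(triisopropylsilyloxy)phenyl]-3-oxabicyclo[3.1.0]hexan-2-one (ring C endo) | O=C1OC[C@@H]2[C@H]1[C@@H]2c1cc(OC)c(O[Si](C(C)C)(C(C)C)C(C)C)c(OC)c1 | intermediate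
10 | formaldehyde (as paraformaldehyde) | C=O | starting material
11 | (3aS,4R,6aS)-4-[3,5-dimethoxy-4-(triisopropylsilyloxy)phenyl]tetrahydro-1H,3H-furo[3,4-c]furan-1-one | O=C1OC[C@@H]2[C@H]1CO[C@H]2c1cc(OC)c(O[Si](C(C)C)(C(C)C)C(C)C)c(OC)c1 | intermediate
12 | (3aS,4R,6aS)-4-[3,5-dimethoxy-4-(triisopropylsilyloxy)phenyl]tetrahydro-1H,3H-furo[3,4-c]furan-1-ol (both anomers) | OC1OC[C@@H]2[C@H]1CO[C@H]2c1cc(OC)c(O[Si](C(C)C)(C(C)C)C(C)C)c(OC)c1 | intermediate
13 | 4-bromo-2-methoxyphenol | COc1cc(Br)ccc1O | starting material
14 | bromoacetic acid | OC(=O)CBr | starting material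
15 | 2-(4-bromo-2-methoxyphenoxy)acetic acid | COc1cc(Br)ccc1OCC(=O)O | intermediate
16 | (R)-4-benzyloxazolidin-2-one | O=C1N[C@H](Cc2ccccc2)CO1 | starting material
17 | 2-(4-bromo-2-methoxyphenoxy)acetic pivalic anhydride | COc1cc(Br)ccc1OCC(=O)OC(=O)C(C)(C)C | intermediate
18 | (R)-4-benzyl-3-[2-(4-bromo-2-methoxyphenoxy)acetyl]oxazolidin-2-one | COc1cc(Br)ccc1OCC(=O)N1C(=O)OC[C@H]1Cc1ccccc1 | intermediate
19 | vanillin | COc1cc(C=O)ccc1O | starting material
20 | 3-methoxy-4-(triisopropylsilyloxy)benzaldehyde | COc1cc(C=O)ccc1O[Si](C(C)C)(C(C)C)C(C)C | intermediate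
21 | Z-dibutylboron enolate of 18 | CCCCB(CCCC)O/C(=C\Oc1ccc(Br)cc1OC)N1C(=O)OC[C@H]1Cc1ccccc1 | intermediate
22 | (R)-4-benzyl-3-[(2R,3S)-2-(4-bromo-2-methoxyphenoxy)-3-hydroxy-3-[3-methoxy-4-(triisopropylsilyloxy)phenyl]propanoyl]oxazolidin-2-one | COc1cc([C@H](O)[C@H](C(=O)N2C(=O)OC[C@H]2Cc2ccccc2)Oc2ccc(Br)cc2OC)ccc1O[Si](C(C)C)(C(C)C)C(C)C | intermediate
23 | (1S,2S)-2-(4-bromo-2-methoxyphenoxy)-1-[3-methoxy-4-(triisopropylsilyloxy)phenyl]propane-1,3-diol | COc1cc([C@H](O)[C@H](CO)Oc2ccc(Br)cc2OC)ccc1O[Si](C(C)C)(C(C)C)C(C)C | intermediate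
24 | 1,3-bis(tert-butyldimethylsilyl) ether of 23 | COc1cc([C@H](O[Si](C)(C)C(C)(C)C)[C@H](CO[Si](C)(C)C(C)(C)C)Oc2ccc(Br)cc2OC)ccc1O[Si](C(C)C)(C(C)C)C(C)C | intermediate
25 | aryllithium from 24 (Li in place of Br) | COc1cc([C@H](O[Si](C)(C)C(C)(C)C)[C@H](CO[Si](C)(C)C(C)(C)C)Oc2ccc([Li])cc2OC)ccc1O[Si](C(C)C)(C(C)C)C(C)C | intermediate
26 | diol: (7R,8S,8'S)-configured 2-aryl-3-(hydroxymethyl)tetrahydrofuran bearing the ring B carbinol C7' (both epimers) on C8'; chain (7''S,8''S) | OC[C@@H]1[C@H](C(O)c2ccc(O[C@@H](CO[Si](C)(C)C(C)(C)C)[C@@H](O[Si](C)(C)C(C)(C)C)c3ccc(O[Si](C(C)C)(C(C)C)C(C)C)c(OC)c3)c(OC)c2)CO[C@H]1c1cc(OC)c(O[Si](C(C)C)(C(C)C)C(C)C)c(OC)c1 | intermediate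
27 | tetrasilylated target (7R,7'R,8S,8'S,7''S,8''S) | COc1cc([C@H](O[Si](C)(C)C(C)(C)C)[C@H](CO[Si](C)(C)C(C)(C)C)Oc2ccc([C@@H]3OC[C@@H]4[C@H]3CO[C@H]4c3cc(OC)c(O[Si](C(C)C)(C(C)C)C(C)C)c(OC)c3)cc2OC)ccc1O[Si](C(C)C)(C(C)C)C(C)C | intermediate
28 | CNP0255927.3 (7R,7'R,8S,8'S,7''S,8''S) | COc1cc([C@H](O)[C@H](CO)Oc2ccc([C@@H]3OC[C@@H]4[C@H]3CO[C@H]4c3cc(OC)c(O)c(OC)c3)cc2OC)ccc1O | target

**Step count and risks**

Total step count: 17. Longest linear sequence: 11 steps (steps 1–8 and 15–17, from syringaldehyde).

Steps most likely to fail: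

Step 7 (the step that carries the new method). The single lactone acceptor may not polarise the C7–C8' bond enough for ring opening under conditions that formaldehyde tolerates. The enolate may add to formaldehyde intermolecularly before C7 is captured, which gives a trans lactone that cannot cyclise. The Lewis acid may also hydroxymethylate ring C, or epimerise the cyclopropane at C7 before capture or re-ionise the C7–O bond of 11, either of which erodes the exo configuration. The fallback uses known chemistry, sets out from allylic alcohol 5 and comes back at furofuranone 11. Acylation of 5 with methyl malonyl chloride (pyridine, CH2Cl2, 0 °C) should give the mixed malonate F1, and diazo transfer (4-acetamidobenzenesulfonyl azide, Et3N, MeCN) the diazomalonate F2. Copper-catalysed intramolecular cyclopropanation (CuOTf with a chiral bis(oxazoline) such as t-Bu-box of the hand that gives the configuration of 9, CH2Cl2, reflux; enantiomeric purity raised by crystallisation if needed) should give the geminal lactone ester cyclopropane F3. This is a cyclopropane-1,1-dicarbonyl compound, the class for which the Lewis acid (3+2) annulation with aldehydes is established (Sn(OTf)2 or Sc(OTf)3, paraformaldehyde, CH2Cl2); it proceeds with inversion at C7 and should give the ester-bearing furofuranone F4. Dealkoxycarbonylation (LiI, pyridine, reflux), in which protonation of the lactone enolate can only give the cis-fused bicycle, returns 11.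

Step 16. Ionisation may not stay confined to C7': the C7–O bond of the first tetrahydrofuran may also ionise (epimerisation at C7), silyl ethers may be lost, or closure may not be fully exo selective. The fallback sets out from lactol 12 and aryl bromide 24 and comes back at 27 without passing through 26. Acetylation of 12 (Ac2O, pyridine, DMAP) gives the anomeric acetate F5. Bromide 24 is converted through aryllithium 25 (t-BuLi, THF, −78 °C) and ZnBr2 into the arylzinc bromide F6. BF3·OEt2 at −78 °C generates the bicyclic oxocarbenium ion from F5, and F6 adds to it from the convex face (C-glycosylation-type arylation of a cyclic oxocarbenium ion). This forms the C7'–aryl bond last and places ring B exo, giving 27 directly.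

Step 15. The lithium lactolate may open too slowly, so that the aryllithium is lost to proton transfer, or the open aldehyde may enolise and epimerise at C8'. The fallback sets out from lactone 11 and aryllithium 25 and comes back at diol 26. Single addition of 25 to 11 at −78 °C (acylation of the aryllithium by the lactone, stopped at the lithium hemiketal) gives after work-up the hydroxy ketone F7, which should exist largely as its cyclic hemiketal. Reduction with NaBH4 in MeOH at 0 °C gives 26 as the same epimeric mixture.

Further compounds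
F1 | step 7 | (Z)-3-[3,5-dimethoxy-4-(triisopropylsilyloxy)phenyl]prop-2-en-1-yl methyl malonate | COC(=O)CC(=O)OC/C=C\c1cc(OC)c(O[Si](C(C)C)(C(C)C)C(C)C)c(OC)c1
F2 | step 7 | (Z)-3-[3,5-dimethoxy-4-(triisopropylsilyloxy)phenyl]prop-2-en-1-yl methyl 2-diazomalonate | COC(=O)C(=[N+]=[N-])C(=O)OC/C=C\c1cc(OC)c(O[Si](C(C)C)(C(C)C)C(C)C)c(OC)c1
F3 | step 7 | methyl 6-endo-[3,5-dimethoxy-4-(triisopropylsilyloxy)phenyl]-2-oxo-3-oxabicyclo[3.1.0]hexane-1-carboxylate (9 with CO2Me on C8') | O=C1OC[C@@H]2[C@@]1(C(=O)OC)[C@@H]2c1cc(OC)c(O[Si](C(C)C)(C(C)C)C(C)C)c(OC)c1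
F4 | step 7 | methyl ester of the furofuranone (11 with CO2Me on C8') | O=C1OC[C@@H]2[C@@]1(C(=O)OC)CO[C@H]2c1cc(OC)c(O[Si](C(C)C)(C(C)C)C(C)C)c(OC)c1
F5 | step 16 | anomeric acetate of lactol 12 | CC(=O)OC1OC[C@@H]2[C@H]1CO[C@H]2c1cc(OC)c(O[Si](C(C)C)(C(C)C)C(C)C)c(OC)c1
F6 | step 16 | arylzinc bromide from 24 (ZnBr in place of Br) | COc1cc([C@H](O[Si](C)(C)C(C)(C)C)[C@H](CO[Si](C)(C)C(C)(C)C)Oc2ccc([Zn]Br)cc2OC)ccc1O[Si](C(C)C)(C(C)C)C(C)C
F7 | step 15 | hydroxy ketone (C7' ketone corresponding to diol 26) | OC[C@@H]1[C@H](C(=O)c2ccc(O[C@@H](CO[Si](C)(C)C(C)(C)C)[C@@H](O[Si](C)(C)C(C)(C)C)c3ccc(O[Si](C(C)C)(C(C)C)C(C)C)c(OC)c3)c(OC)c2)CO[C@H]1c1cc(OC)c(O[Si](C(C)C)(C(C)C)C(C)C)c(OC)c1
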